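A direct plan would take methyl 2,4,6-trihydroxybenzoate A1 and methylate its 4-hydroxyl, add the ring methyl by formylation and hydrogenolysis, C-acylate the last free ring carbon and remove the ester by saponification and decarboxylation.
It would thus reach the monomer 1-(4,6-dihydroxy-2-methoxy-3-methylphenyl)-3-methylbutan-1-one A2 and would join two molecules of it at the end through formaldehyde A3 as the one-carbon bridge.
Its weakest steps would be:
- the ester blocking and unblocking together with the formylation/hydrogenolysis pair: an ester would be carried only to steer two substitutions and then burnt off, and two steps would be spent on one methyl group, so five ring-decoration steps would buy little complexity;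
- the mono-O-methylation: its choice among three phenols would rest only on one equivalent of base and on hydrogen bonding to the ester;
- the formaldehyde coupling: it would be run last, on all of the monomer, through a reactive methide that solvent or a phenol oxygen could also intercept.

**Plan of the new route** (target locants: C1' acyl, C2' OH, C3' CH2 bridge, C4' OH, C5' CH3, C6' OCH3)
The retrosynthesis cuts the ring bond C2'–C3' in both halves at once; each benzene ring is then an isomer of a 3-acyl-4-methoxy-5-methyl-2-pyranone whose ring oxygen sits where C3' will be.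
Feature used: C2'(OH), C1'(acyl), C6'(OMe), C5'(Me) and C4'(OH) map one-to-one on C2, C3, C4, C5 and C6 of the pyranone, and C3'–CH2–C3' is the (CH2)3 chain of glutaric acid.
Order: the bridge is bought, the two pyranone rings arise next in a two-directional sequence, and both benzene rings arise last and together by a double pyranone-to-benzene isomerisation that copies the polyketide Claisen closure of acylphloroglucinol biosynthesis.
The pyranone has one hydroxyl, the one to be methylated, so no blocking ester and no choice between phenols arise; no formaldehyde coupling is needed and the last step loses no atom.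

Key step: step 5

Remark: the target is achiral, so no stereocentre has to be set; 5, 9 and 12 are drawn as one tautomer of their keto–enol mixtures.

**Step 1**
Reactants: 1 pentanedioyl dichloride (glutaryl dichloride); 2 N,O-dimethylhydroxylamine hydrochloride
Product: 3 N1,N5-dimethoxy-N1,N5-dimethylpentanediamide
Conditions: 2 (2.2 equiv), Et3N (4.5 equiv), CH2Cl2, 0 °C to rt
Reagents that add atoms: N,O-dimethylhydroxylamine hydrochloride (CNOC.Cl)
Why: Twofold N-acylation by the acid chloride (Weinreb amide formation) should give a stable bis-acylating agent that carries the future bridge CH2 and both C3' carbons and cannot close to an anhydride.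

**Step 2**
Reactants: 3 N1,N5-dimethoxy-N1,N5-dimethylpentanediamide; 4 methyl 3-oxopentanoate
Product: 6 6,6'-(propane-1,3-diyl)bis(4-hydroxy-5-methyl-2H-pyran-2-one), via tetraketo diester 5 (not isolated)
Conditions: 4 (3.2 equiv), NaH (3.2 equiv) then n-BuLi (3.2 equiv), THF, 0 °C; add 3, −78 to 0 °C; aq. HCl; crude, DBU (2.2 equiv), PhMe, 90 °C; then aq. HCl
Reagents that add atoms: methyl 3-oxopentanoate (CCC(=O)CC(=O)OC)
Why: γ-Acylation of the β-keto ester dianion by the Weinreb amide (crossed Claisen condensation) should acylate each end once, because the chelated tetrahedral adduct survives until the acid quench, and DBU should then lactonise each 3,5-dioxo ester through its enol oxygen to the 4-hydroxy-2-pyranone, in which the two transient stereocentres of 5 vanish.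

**Step 3**
Reactants: 6 6,6'-(propane-1,3-diyl)bis(4-hydroxy-5-methyl-2H-pyran-2-one); 7 3-methylbutanoic acid
Product: 9 6,6'-(propane-1,3-diyl)bis[4-hydroxy-5-methyl-3-(3-methylbutanoyl)-2H-pyran-2-one], via bis(enol ester) 8 (not isolated)
Conditions: 7 (2.4 equiv), DCC (2.6 equiv), DMAP (0.5 equiv), PhMe, rt then 80 °C
Reagents that add atoms: 3-methylbutanoic acid (CC(C)CC(=O)O)
Why: Steglich O-acylation of the vinylogous acid followed by DMAP-mediated O-to-C acyl migration (Fries-type) should place the acyl group at C3, the only free nucleophilic ring carbon since C5 carries the methyl group, and the product is held as a chelated enol.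

**Step 4**
Reactants: 9 6,6'-(propane-1,3-diyl)bis[4-hydroxy-5-methyl-3-(3-methylbutanoyl)-2H-pyran-2-one]; 10 dimethyl sulfate
Product: 11 6,6'-(propane-1,3-diyl)bis[4-methoxy-5-methyl-3-(3-methylbutanoyl)-2H-pyran-2-one]
Conditions: Me2SO4 (3 equiv), K2CO3 (3 equiv), acetone, reflux
Reagents that add atoms: dimethyl sulfate (COS(=O)(=O)OC)
Why: O-Alkylation of the vinylogous carboxylate (Williamson-type) with a hard methylating agent should give the 4-methoxy-2-pyranone, because each ring has only one acidic hydroxyl and methylation at O4 keeps the 2-pyranone conjugation.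

**Step 5**
Reactants: 11 6,6'-(propane-1,3-diyl)bis[4-methoxy-5-methyl-3-(3-methylbutanoyl)-2H-pyran-2-one]
Product: 13 1,1'-[methylenebis(2,4-dihydroxy-6-methoxy-5-methyl-3,1-phenylene)]bis(3-methylbutan-1-one), via ring-opened bis(keto ester) 12 (not isolated)
Conditions: Mg(OMe)2 (8 equiv), MeOH (0.02 M), 65 to 110 °C (sealed vessel), N2; then 1 M HCl
Reagents that add atoms: none
Why: Proposed new method: methoxide should add to the lactone carbonyl C2 of each pyranone and open the ring to the methyl ester 12, whose freed ketone (old C6, new C4') enolises under excess Mg(OMe)2 toward the side-chain CH2 (new C3'); this carbon attacks the ester carbon (new C2') in a Dieckmann-type intramolecular Claisen condensation, methoxide is expelled and the cyclohexadienone tautomerises to the magnesium phenoxide, so that the old ring oxygen ends as 4'-OH, the lactone carbonyl as 2'-OH and the 4-OMe as 6'-OMe. The closest known reaction types are the Mg(OMe)2-mediated conversion of 4-hydroxy-6-(2-oxoalkyl)-2-pyranones into acylphloroglucinols and the NaOMe-mediated isomerisation of 4-methoxy-6-methyl-2-pyranone to 5-methoxyresorcinol; not shown before are the 3-acyl-2-pyranone substrate class and a nucleophilic carbon activated by a single ketone. Each benzene ring is closed through the bond C2'–C3' in a 6-(enolendo)-exo-trig mode, the two closures being identical and independent, which is why the symmetric bridge can be carried through untouched. No stereocentre is formed, and the transient ones at C4 and C10 of 12 disappear on aromatisation. The selectivity needed is Claisen attack on the ester and not aldol attack of the same carbon on the isovaleryl carbonyl (which would lead to an isomeric benzoate): ring opening delivers the ester cis to the enolisable arm across the C=C(OMe) bond, and under excess Mg(OMe)2 the chain should be present as a chelated polyenolate in which charge from C5' is delocalised into the isovaleryl carbonyl, which is thereby an enolate oxygen and no electrophile, while loss of methoxide and aromatisation make the Claisen path irreversible. Methoxide as the only nucleophile makes any addition–elimination at the methoxy-bearing carbon degenerate, so the methyl ether is kept.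

**Compound list**
1 | pentanedioyl dichloride (glutaryl dichloride) | O=C(Cl)CCCC(=O)Cl | starting material
2 | N,O-dimethylhydroxylamine hydrochloride | CNOC.Cl | starting material
3 | N1,N5-dimethoxy-N1,N5-dimethylpentanediamide | CON(C)C(=O)CCCC(=O)N(C)OC | intermediate
4 | methyl 3-oxopentanoate | CCC(=O)CC(=O)OC | starting material
5 | dimethyl 4,10-dimethyl-3,5,9,11-tetraoxotridecanedioate (mixture of epimers and enol forms) | COC(=O)CC(=O)C(C)C(=O)CCCC(=O)C(C)C(=O)CC(=O)OC | intermediate
6 | 6,6'-(propane-1,3-diyl)bis(4-hydroxy-5-methyl-2H-pyran-2-one) | Cc1c(O)cc(=O)oc1CCCc1oc(=O)cc(O)c1C | intermediate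
7 | 3-methylbutanoic acid (isovaleric acid) | CC(C)CC(=O)O | starting material
8 | propane-1,3-diylbis(5-methyl-2-oxo-2H-pyran-6,4-diyl) bis(3-methylbutanoate) (bis(enol ester)) | Cc1c(OC(=O)CC(C)C)cc(=O)oc1CCCc1oc(=O)cc(OC(=O)CC(C)C)c1C | intermediate
9 | 6,6'-(propane-1,3-diyl)bis[4-hydroxy-5-methyl-3-(3-methylbutanoyl)-2H-pyran-2-one] | Cc1c(O)c(C(=O)CC(C)C)c(=O)oc1CCCc1oc(=O)c(C(=O)CC(C)C)c(O)c1C | intermediate
10 | dimethyl sulfate | COS(=O)(=O)OC | starting material
11 | 6,6'-(propane-1,3-diyl)bis[4-methoxy-5-methyl-3-(3-methylbutanoyl)-2H-pyran-2-one] | Cc1c(OC)c(C(=O)CC(C)C)c(=O)oc1CCCc1oc(=O)c(C(=O)CC(C)C)c(OC)c1C | intermediate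
12 | dimethyl (2E,11E)-3,11-dimethoxy-4,10-dimethyl-2,12-bis(3-methylbutanoyl)-5,9-dioxotrideca-2,11-dienedioate (C4 and C10 as epimer mixture; present as its magnesium enolate) | COC(=O)/C(C(=O)CC(C)C)=C(/OC)C(C)C(=O)CCCC(=O)C(C)/C(OC)=C(\C(=O)OC)C(=O)CC(C)C | intermediate
13 | 1,1'-[methylenebis(2,4-dihydroxy-6-methoxy-5-methyl-3,1-phenylene)]bis(3-methylbutan-1-one) = 3',3'''-methylenebis(2',4'-dihydroxy-6'-methoxy-β,5'-dimethylbutyrophenone), achiral | COc1c(C)c(O)c(Cc2c(O)c(C)c(OC)c(C(=O)CC(C)C)c2O)c(O)c1C(=O)CC(C)C | target

**Step count:** 5 steps in total; longest linear sequence 5 steps.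

**Steps most likely to fail**

Step 5. The same carbon could close by aldol addition onto the isovaleryl carbonyl in place of the Claisen closure, the second ring could lag behind the first, or the acyl group could be lost to methoxide. The fallback moves the ring transformation ahead of the acylation and uses known reaction types only. It sets out from 6, which would be O-methylated (Me2SO4, K2CO3, acetone) to 6,6'-(propane-1,3-diyl)bis(4-methoxy-5-methyl-2H-pyran-2-one) F1. With no ketone present, this bis-pyranone would be isomerised by NaOMe in MeOH in a sealed vessel at about 180 °C, the ring opening and Claisen reclosure that turns 4-methoxy-6-methyl-2-pyranone into 5-methoxyresorcinol, to 2,2'-methylenebis(5-methoxy-4-methylbenzene-1,3-diol) F2. Friedel–Crafts C-acylation of the single free position of each ring (between OH and OMe) with 3-methylbutanoic anhydride and BF3·OEt2, followed by hydrolysis of the boron chelate in aqueous MeOH, would return to the route at 13.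

Step 4. The ambident tricarbonyl anion could be methylated at the side-chain enol oxygen, at the lactone oxygen or at C3. The fallback reverses the polarity: from 9, TsCl and Et3N in CH2Cl2 would give the bis-sulfonate propane-1,3-diylbis[5-methyl-3-(3-methylbutanoyl)-2-oxo-2H-pyran-6,4-diyl] bis(4-methylbenzenesulfonate) F3. NaOMe in MeOH/THF at 0 °C would then bring in the methoxy oxygen by addition–elimination at C4, the carbon marked by the leaving group, and return to the route at 11.

Step 2. Proton transfer from the adduct could quench the dianion, acylation could stop after one end, or the 1,5-related ketones of 5 could undergo aldol closure during the DBU treatment. The fallback builds the pyranones through acylketenes. It sets out from 1 and 6-ethyl-2,2-dimethyl-4H-1,3-dioxin-4-one F4 (from tert-butyl 3-oxopentanoate, acetone, Ac2O and H2SO4). The dioxinone would be deprotonated at the ethyl CH2 with LiN(SiMe3)2 in THF at −78 °C and acylated by 1 to 2,8-bis(2,2-dimethyl-4-oxo-4H-1,3-dioxin-6-yl)nonane-3,7-dione F5 as a mixture of epimers. Heating this dione in PhMe at 110 °C would release acetone by retro-hetero-Diels–Alder reaction, and the enol oxygen would trap each acylketene, returning to the route at 6.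

**Further compounds**
F1 | step 5 | 6,6'-(propane-1,3-diyl)bis(4-methoxy-5-methyl-2H-pyran-2-one) | Cc1c(OC)cc(=O)oc1CCCc1oc(=O)cc(OC)c1C
F2 | step 5 | 2,2'-methylenebis(5-methoxy-4-methylbenzene-1,3-diol) | COc1cc(O)c(Cc2c(O)cc(OC)c(C)c2O)c(O)c1C
F3 | step 4 | propane-1,3-diylbis[5-methyl-3-(3-methylbutanoyl)-2-oxo-2H-pyran-6,4-diyl] bis(4-methylbenzenesulfonate) | Cc1ccc(cc1)S(=O)(=O)Oc1c(C)c(CCCc2oc(=O)c(C(=O)CC(C)C)c(OS(=O)(=O)c3ccc(C)cc3)c2C)oc(=O)c1C(=O)CC(C)C
F4 | step 2 | 6-ethyl-2,2-dimethyl-4H-1,3-dioxin-4-one | CCC1=CC(=O)OC(C)(C)O1
F5 | step 2 | 2,8-bis(2,2-dimethyl-4-oxo-4H-1,3-dioxin-6-yl)nonane-3,7-dione | CC(C(=O)CCCC(=O)C(C)C1=CC(=O)OC(C)(C)O1)C1=CC(=O)OC(C)(C)O1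
A1 | direct plan | methyl 2,4,6-trihydroxybenzoate | COC(=O)c1c(O)cc(O)cc1O
A2 | direct plan | 1-(4,6-dihydroxy-2-methoxy-3-methylphenyl)-3-methylbutan-1-one | COc1c(C)c(O)cc(O)c1C(=O)CC(C)C
A3 | direct plan | formaldehyde | C=O
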